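**Retrosynthetic overview**
- Feature: the acyl half is a straight C37 chain (C1 ester carbonyl to C37 methyl) with no branch, heteroatom or unsaturation, so an internal CH2–CH2 bond can serve as the seam. The only ring, the para-disubstituted benzene of the 4-hydroxyphenethyl unit, is bought intact.
- Disconnection A: the ester C1(=O)–O bond, giving heptatriacontanoic acid and 2-(4-benzyloxyphenyl)ethanol; the phenol stays masked as a benzyl ether until the last step.
- Disconnection B: the C14–C15 bond of the chain, giving two carboxylic acids that each lose CO2 at an anode: the C15 half ester supplies C1–C14 and tetracosanoic acid supplies C15–C37.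
- Ring formation: none. No ring is built and the target has no stereocenter.

Key step: step 3

Assumption: chain atoms are numbered from the ester carbonyl (C1) to the terminal methyl (C37); carboxylate salts that exist only before acidic work-up (steps 2 and 4) are treated as work-up forms of the acids and carry no number.

Step 1
Reactants: 1 pentadecanedioic acid
Product: 2 dimethyl pentadecanedioate
Conditions: MeOH (solvent), H2SO4 (cat.), reflux
Reagents that add atoms: methanol, SMILES CO
Why: Fischer esterification in a large excess of methanol should drive both unhindered carboxyl groups to the methyl ester.

Step 2
Reactants: 2 dimethyl pentadecanedioate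
Product: 3 15-methoxy-15-oxopentadecanoic acid (methyl hydrogen pentadecanedioate)
Conditions: Ba(OH)2 (0.5 equiv), dry MeOH, 20 °C; then 2 M HCl, Et2O
Reagents that add atoms: barium hydroxide, SMILES [Ba+2].[OH-].[OH-]
Why: Controlled half-saponification with one hydroxide per diester should stop after the first ester, because the barium salt of the half ester precipitates from methanol and is withdrawn from further hydrolysis.

Step 3
Reactants: 3 15-methoxy-15-oxopentadecanoic acid (about 3 equiv); 4 tetracosanoic acid
Product: 7 methyl heptatriacontanoate, via 14-methoxy-14-oxotetradecyl radical 5 (not isolated), via tricosyl radical 6 (not isolated)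
Conditions: NaOMe (about 5 mol% of total acid), MeOH/heptane, 50–55 °C, smooth Pt anode, Pt cathode, undivided cell, constant current about 0.25 A cm-2, until the electrolyte turns faintly alkaline
Reagents that add atoms: none
Why: Each carboxylate is oxidised at the platinum anode in a one-electron step to an acyloxy radical that ejects CO2, leaving the primary radicals 5 and 6 in a dense layer at the electrode, where they combine to form the C14–C15 bond of 7; this is a mixed Kolbe electrolysis, the classical lengthening of a fatty acid with a dicarboxylic half ester. No ring is closed and no stereocenter is created, so the step needs only chemoselectivity at the anode and cross- over homo-coupling. The one-electron path should prevail over further oxidation to cations (Hofer–Moest alcohols, ethers, alkenes) because both radicals are primary and carry no alpha substituent, the anode is smooth platinum, the current density is high and the medium stays weakly acidic through only slight neutralisation. Cross-coupling is statistical, so half ester 3 is supplied in roughly threefold excess to make the scarce radical 6 meet 5 more often than itself. The C28 diester from homo-coupling of 3 and the small amount of C46 alkane from 4 differ from 7 by one ester group each and should be removed by chromatography on silica or by crystallisation. The methyl ester end of 3 is inert at the anode, and the oxidisable aryl ether is kept out of the cell by attaching it only afterwards.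

Step 4
Reactants: 7 methyl heptatriacontanoate
Product: 8 heptatriacontanoic acid
Conditions: KOH, EtOH/H2O/toluene, reflux; then aq. HCl (hot)
Reagents that add atoms: potassium hydroxide, SMILES [K+].[OH-]
Why: Saponification of the unhindered methyl ester (acyl substitution by hydroxide) should go to completion in a toluene-containing alcoholic medium that keeps the waxy ester dissolved, and acidification frees the acid.

Step 5
Reactants: 8 heptatriacontanoic acid
Product: 9 heptatriacontanoyl chloride
Conditions: (COCl)2, DMF (cat.), toluene, 50 °C; evaporate
Reagents that add atoms: oxalyl chloride, SMILES O=C(Cl)C(=O)Cl
Why: Vilsmeier-type activation by oxalyl chloride with catalytic DMF converts the acid into its acid chloride with only gaseous by-products, and warm toluene keeps the long chain in solution.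

Step 6
Reactants: 9 heptatriacontanoyl chloride; 10 2-(4-benzyloxyphenyl)ethanol
Product: 11 2-(4-benzyloxyphenyl)ethyl heptatriacontanoate
Conditions: pyridine, DMAP (cat.), toluene, 50 °C
Reagents that add atoms: none
Why: DMAP-catalysed nucleophilic acyl substitution of the acid chloride by the unhindered primary alcohol, with pyridine taking up HCl, should give the ester cleanly because the benzyl ether masks the phenol and leaves only the aliphatic oxygen to be acylated.

Step 7
Reactants: 11 2-(4-benzyloxyphenyl)ethyl heptatriacontanoate
Product: 12 2-(4-hydroxyphenyl)ethyl heptatriacontanoate (target)
Conditions: H2 (1 atm), 10% Pd/C, THF/EtOAc, 40 °C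
Reagents that add atoms: none
Why: Catalytic hydrogenolysis cleaves the benzylic C–O bond of the aryl benzyl ether, while the alkyl ester, whose oxygen sits on a homobenzylic carbon, and the arene should be untouched under one atmosphere of hydrogen.

**Compound list**
1 | pentadecanedioic acid | OC(=O)CCCCCCCCCCCCCC(=O)O | starting material
2 | dimethyl pentadecanedioate | COC(=O)CCCCCCCCCCCCCC(=O)OC | intermediate
3 | 15-methoxy-15-oxopentadecanoic acid (methyl hydrogen pentadecanedioate) | COC(=O)CCCCCCCCCCCCCC(=O)O | intermediate
4 | tetracosanoic acid | CCCCCCCCCCCCCCCCCCCCCCCC(=O)O | starting material
5 | 14-methoxy-14-oxotetradecyl radical | [CH2]CCCCCCCCCCCCC(=O)OC | intermediate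
6 | tricosyl radical | [CH2]CCCCCCCCCCCCCCCCCCCCCC | intermediate
7 | methyl heptatriacontanoate | CCCCCCCCCCCCCCCCCCCCCCCCCCCCCCCCCCCCC(=O)OC | intermediate
8 | heptatriacontanoic acid | CCCCCCCCCCCCCCCCCCCCCCCCCCCCCCCCCCCCC(=O)O | intermediate
9 | heptatriacontanoyl chloride | CCCCCCCCCCCCCCCCCCCCCCCCCCCCCCCCCCCCC(=O)Cl | intermediate
10 | 2-(4-benzyloxyphenyl)ethanol | OCCc1ccc(OCc2ccccc2)cc1 | starting material
11 | 2-(4-benzyloxyphenyl)ethyl heptatriacontanoate | CCCCCCCCCCCCCCCCCCCCCCCCCCCCCCCCCCCCC(=O)OCCc1ccc(OCc2ccccc2)cc1 | intermediate
12 | 2-(4-hydroxyphenyl)ethyl heptatriacontanoate | CCCCCCCCCCCCCCCCCCCCCCCCCCCCCCCCCCCCC(=O)OCCc1ccc(O)cc1 | target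

Total step count: 7
Longest linear sequence: 7 steps (steps 1 to 7, from 1 to 12)

**Steps most likely to fail**

Step 3. The anodic coupling may fail as a process: the waxy products can coat the anode and choke the current, two-electron over-oxidation can take over, or homo-coupling can dominate so that the separation becomes impractical. The fallback makes the same kind of CH2–CH2 seam one carbon further along (C15–C16) by a polar cross-coupling. It sets out from half ester 3. The free acid is reduced chemoselectively with BH3·THF (THF, 0 °C to room temperature), which spares the methyl ester, to give methyl 15-hydroxypentadecanoate F1. Appel bromination (CBr4, PPh3, CH2Cl2, 0 °C) then gives methyl 15-bromopentadecanoate F2. Bought 1-bromodocosane F3 is converted with Mg turnings in THF into docosylmagnesium bromide F4. F4 is coupled with F2 under Li2CuCl4 catalysis (THF/NMP, −10 to 0 °C), where an alkyl Grignard reagent substitutes a primary bromide faster than it adds to an ester. This should give methyl heptatriacontanoate 7, where the route is rejoined before step 4.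

Step 2. The half-saponification may fail as a process: hydrolysis can run on to the diacid, or the barium salt may not precipitate cleanly, so that a statistical mixture results. The fallback replaces hydrolysis by acid-catalysed ester interchange and sets out from diacid 1 and diester 2. Equimolar amounts are heated with a little methanol and concentrated HCl in di-n-butyl ether at reflux, so that the carboxyl and ester groups redistribute to a mixture rich in the half ester. The diacid is removed by its insolubility in light petroleum and the diester by extraction of the half ester as its salt; both are recycled. The fallback comes back to the route at 3 and makes no new compound.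

Step 6. The acylation may fail as a process: the moisture-sensitive acid chloride can hydrolyse, or the waxy acyl donor can fall out of solution, leaving the conversion incomplete. The fallback avoids any activated acyl species and sets out from methyl ester 7 and alcohol 10. The two are heated with catalytic Bu2SnO in toluene at reflux while methanol is removed through 4 Å molecular sieves in a Soxhlet thimble. This tin-catalysed transesterification should give 11 directly, bypassing steps 4 and 5, and the route is rejoined at 11 before step 7. It makes no new compound.

**Further compounds**
F1 | step 3 | methyl 15-hydroxypentadecanoate | COC(=O)CCCCCCCCCCCCCCO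
F2 | step 3 | methyl 15-bromopentadecanoate | COC(=O)CCCCCCCCCCCCCCBr
F3 | step 3 | 1-bromodocosane (bought) | CCCCCCCCCCCCCCCCCCCCCCBr
F4 | step 3 | docosylmagnesium bromide | CCCCCCCCCCCCCCCCCCCCCC[Mg]Br
F0 | step 2 | none | none
F0 | step 6 | none | none
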